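## Structural features

The target 25 is a tetracycle. A 5,6-dimethyl-2-pyrone (ring A) is fused through C3' and the C4' oxygen to a dihydropyran (ring B); ring B shares the C1–C7 bond with a cycloheptane (ring C); ring C shares the C4–C5 bond with a 5,5-dimethylcyclopent-2-enone (ring D). Ring C is numbered C1 (hemiketal carbon, S), C2 (secondary carbinol, R), C3 (ketone), C4 (tertiary carbinol, R), C5 (β-carbon of the ring D enone), C6 (CHCH3, R) and C7 (CH, R, carrying the methylene C11 that leads to C3'). Ring D is completed by C8 (enone α-CH), C9 (C=O) and C10 (CMe2). Calling β the face of ring C that carries the C4 hydroxyl, the C1 hydroxyl and C11 are β; the ring B oxygen, the C2 hydroxyl and the C6 methyl are α. C7, C1 and C2 are contiguous and C6 adjoins C7, whereas C4 is insulated by the C3 ketone and by sp2 C5. The fragile groups are the hemiketal (ring–chain tautomerism makes C1, C2 and C7 epimerisable), the tertiary α-ketol at C4 (also an aldol adduct of C9, so retro-aldol through C4–C10 and α-ketol shift are possible) and the pyrone lactone. The real difficulty is the seven-membered ring with C4 and C6, the two centres that no equilibration can repair, together with the dense oxidation on C1–C4. The key step exploits the C5–C6 bond: a secondary radical at C6, made from a terminal vinyl group whose CH2 becomes the C6 methyl, can add to C5 of a 4-hydroxycyclopent-2-enone and so close ring C.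

## Logic of the disconnections

25 ⇒ 23. The C1–OH and C2–OH bonds are cut (retro oxidative hydration of a C1=C2 enol ether). The hemiketal and the α-ketol then arise together in the last step, and C1 is left to ring–chain equilibration. Two stereocentres and the labile hemiketal disappear, leaving a robust β-aryloxy enone. The forward step must pick the C1=C2 bond over the ring D enone and the pyrone, and attack its α face.

23 ⇒ 21 (through 22). The ring B O–C1 bond is cut and the C3 carbonyl is traced back to a C2–C3 epoxide next to a C1 ketone. A 1,3-dioxygen pattern is the isomerisation product of an α,β-epoxy ketone, and its hemiketal with the pyrone hydroxyl dehydrates only toward C2. Ring B is opened and the oxidation at C3 is reduced to an alkene equivalent. The isomerisation must tolerate an acidic enol, and dehydration must beat transannular ketalisation by the C4 hydroxyl.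

21 ⇒ 17 + 18 (through 20), and 17 ⇒ 16. The C11–C3' bond (conjugate addition) and the C7–C11 bond (aminomethylation) are cut. 18 is a commercial carbon acid, and C7 is the only kinetically enolisable position of 16. Seven carbons leave in one convergent step. C-alkylation at C3' is needed, and C7 must settle trans to the C6 methyl.

16 ⇒ 15 ⇒ 14 ⇒ 13. The epoxide C–O bonds are removed, then the C1 carbonyl is returned to a silyl-protected carbinol. The cis enone is what nucleophilic epoxidation needs, and the masked C1 keeps ring C inert while ring D is adjusted. The epoxidation must distinguish the two enones of 15.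

13 ⇒ 11 (through 12). The C5=C8 π bond is removed. The key step is reductive and leaves ring D saturated; re-oxidation is unambiguous because C10 is quaternary and C1 is still masked. The cost is the loss of the C5 centre, which is intended.

11 ⇒ 10. The C5–C6 bond is cut, opening ring C to a vinyl group and a cyclopentenone. This removes the seven-membered ring and two stereocentres. The forward step needs hydrogen-atom transfer to the vinyl group only, a 7-exo closure faster than radical reduction, and a defined chair. For that reason 10 carries one configuration at C1 (S, silyloxy pseudo-equatorial) and an unprotected, small C4 hydroxyl (pseudo-axial).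

10 ⇒ 9. The Z-alkene is traced to an alkyne. The alkyne allows a C–C bond to C4 by carbonyl addition; the forward step needs cis-selective partial reduction that spares the vinyl group and the enone.

9 ⇒ 5 + 8. The C3–C4 bond is cut to a terminal alkyne and a symmetrical, non-enolisable enedione. The whole carbon framework of 10 becomes two small pieces. The forward step must discriminate the faces of a ketone flanked by a quaternary carbon and a CH=CH unit; because C1 is already fixed, a C4 error is a separable diastereomer.

5 ⇒ 3 ⇒ 1 + 2, and 8 ⇒ 6 (through 7). The C1–C7 bond is cut to an ynal and an allyl metal, with O-silyl and C-silyl groups as the only adjustments; the ring alkene of 8 comes from the saturated dione. The allylation must be enantioselective because C1 steers the key step.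

## Other disconnections considered

Alternative 1: The cut removes ring A: the pyrone C4'–C5' and O1'–C6' bonds are formed last from the ring B carboxylic acid A2 and but-2-yne A3. In the forward step [Cp*RhCl2]2 with Ag2CO3 would metalate the vinylic C–H next to the ring oxygen under carboxylate direction, insert A3 and close the lactone, giving the protected target A1. In its favour: the alkyne is symmetrical, so no regiochemistry arises, and the hemiketal and both hydroxyls are masked, so the last operation is a simple deprotection. In that respect it is better protected than the chosen plan, whose last step is an oxidation. Against it: A2 already contains the whole oxidised tricycle, and a β-alkoxyacrylic acid must be attached to C7 and C1 by extra steps, where the chosen plan adds commercial 18 in one conjugate addition. The C–H activation also needs heat and a stoichiometric silver oxidant next to an α-silyloxy ketone and an enone, and β-alkoxyacrylic acids can lose CO2. It says nothing about rings C and D, so on the central problem the two plans are not in competition; on step economy the chosen plan is shorter at this end.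

Alternative 2: The cut is the C4–C10 bond, with ring D stored as a furan in A5. Peracid would open the furan to the Z-enedione A6, and K2CO3 in methanol would close ring D by aldol addition of the isopropyl ketone enolate to the C4 ketone, giving A4. In its favour: ring D appears with its enone and the tertiary carbinol in one flask from a robust aromatic precursor, with cheap reagents. It needs no separate dehydrogenation, which is better redox economy than the chosen plan, where ring D is reduced in step 6 and re-oxidised in step 7. Against it: C4 is created last, in a reversible aldol, relative to a C6 centre two atoms away across sp2 C5, so its configuration rests on an equilibrium that cannot be predicted. The furan-fused cycloheptane with C6 and C1 must also be built by other chemistry. The late-stage workload (C2 oxygenation, ring B, pyrone) is the same in both plans. Mechanistically the chosen plan sets C4 first, by catalyst control plus diastereomer separation, and then C6 through a cyclic transition state, which is the more controllable order.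

Alternative 3: The cut is the C6–C7 bond. Mn(OAc)3 with Cu(OAc)2 would oxidise the β-keto ester A8 to its α-radical, which adds 7-endo to the ethylidene carbon; divalent copper would then oxidise the tertiary C5 radical to the C5=C8 alkene, giving A7. In its favour: it is also a radical closure of ring C, but oxidative, so the ring D alkene emerges from the cyclisation itself and C7 receives its carbon substituent in the same step. On redox economy it is better than the chosen plan. Against it: C6 would depend on the ethylidene geometry and on the folding of a flexible tether, and the copper-mediated elimination could also run toward C6 and erase that centre. The ester carbon must be reduced and converted before 18 can be attached. Acetic acid at elevated temperature threatens the silyl ether and the ketal. The seven-membered ring closure is equally demanding in both plans; the chosen plan forms the C5–C6 bond instead and fixes C6 through a chair with three pseudo-equatorial groups, at the price of one extra dehydrogenation.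

Key step: step 6

Remarks before the steps.
- Assumption: the hemiketal of 25 (C1–OH β, ring B trans-fused) is taken to be the arrangement favoured by ring–chain equilibration, so a C1 epimer converges on 25.
- Convention: metal enolates, metal acetylides and radicals are treated as reactive intermediates within a step; compounds marked "not isolated" are covalent species that persist between two reagent additions.
- Configuration check: 10 (C4 R, C1 S) and 11 (C4 R, C5 R, C6 R, C1 S) both have the C4 hydroxyl β and, in 11, the C6 methyl α, as in 25; no correction of these structures is needed. The CIP label at the carbinol carbon changes from S in 9 to R in 10 without any change in geometry.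

Step 1
Reactants: 1 3-(trimethylsilyl)prop-2-ynal; 2 allyltributylstannane
Product: 3 (S)-1-(trimethylsilyl)hex-5-en-1-yn-3-ol
Conditions: (S)-BINOL (20 mol%), Ti(OiPr)4 (10 mol%), 4 Å MS, CH2Cl2, −20 °C; H2O
Reagents that add atoms: none
Why: Catalytic asymmetric allylation of an aldehyde with an allylstannane under a chiral BINOL–titanium Lewis acid (Keck allylation), a reaction type used on alkynyl aldehydes; the (S)-ligand should direct the allyl group to the Si face and give the S carbinol, which later becomes the pseudo-equatorial C1 silyloxy group.

Step 2
Reactants: 3 (S)-1-(trimethylsilyl)hex-5-en-1-yn-3-ol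
Product: 5 (S)-tert-butyl(hex-5-en-1-yn-3-yloxy)dimethylsilane, via bis-silylated enyne 4 (not isolated)
Conditions: TBSCl, imidazole, DMF, rt; then MeOH, K2CO3 (0.2 equiv), rt
Reagents that add atoms: tert-butyldimethylsilyl chloride, CC(C)(C)[Si](C)(C)Cl
Why: Imidazole-promoted silylation of the secondary propargylic alcohol, then methanolysis of the C(sp)–SiMe3 bond in the same flask; the hindered O–Si bond is inert to carbonate in methanol and no stereocentre is touched.

Step 3
Reactants: 6 2,2-dimethylcyclopentane-1,3-dione
Product: 8 2,2-dimethylcyclopent-4-ene-1,3-dione, via 4-bromo-2,2-dimethylcyclopentane-1,3-dione 7 (not isolated)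
Conditions: CuBr2 (2.1 equiv), EtOAc/CHCl3, reflux; then Et3N, CH2Cl2, 0 °C
Reagents that add atoms: none
Why: α-Bromination of a ketone with CuBr2 followed by E1cB loss of HBr (the C5 hydrogen is α to the second carbonyl) is a standard dehydrogenation of 2,2-disubstituted cyclopentane-1,3-diones; the quaternary carbon blocks any other enolisation.

Step 4
Reactants: 5 (S)-tert-butyl(hex-5-en-1-yn-3-yloxy)dimethylsilane; 8 2,2-dimethylcyclopent-4-ene-1,3-dione
Product: 9 (S)-4-hydroxy-5,5-dimethyl-4-[(S)-3-(tert-butyldimethylsilyloxy)hex-5-en-1-yn-1-yl]cyclopent-2-en-1-one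
Conditions: Me2Zn (2 equiv), N,N'-bis(3,5-di-tert-butylsalicylidene)-1,2-cyclohexanediamine (20 mol%, the antipode that favours 4S), toluene, rt; H2O
Reagents that add atoms: none
Why: Catalytic enantioselective 1,2-addition of an alkynylzinc (from the terminal alkyne and Me2Zn) to a ketone under a chiral zinc–salen complex; the ketone is non-enolisable, activated by the second carbonyl, and flanked by two very different groups (quaternary carbon against flat CH=CH). Because C1 is already fixed, the C4 epimer is a diastereomer that is removed by chromatography here or after step 5, so the stereochemical purity of 10 does not rest on the catalyst alone.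

Step 5
Reactants: 9 (S)-4-hydroxy-5,5-dimethyl-4-[(S)-3-(tert-butyldimethylsilyloxy)hex-5-en-1-yn-1-yl]cyclopent-2-en-1-one
Product: 10 (R)-4-hydroxy-5,5-dimethyl-4-[(1Z,3S)-3-(tert-butyldimethylsilyloxy)hexa-1,5-dien-1-yl]cyclopent-2-en-1-one
Conditions: H2 (1 atm, 1 equiv), Pd/CaCO3–Pb(OAc)2, quinoline, EtOAc, rt
Reagents that add atoms: none
Why: Syn addition of H2 on poisoned palladium (Lindlar semihydrogenation) gives the Z-alkene; the alkyne binds to the surface much more strongly than the vinyl group or the enone, and uptake is stopped after one equivalent. No stereocentre is formed.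

Step 6
Reactants: 10 (R)-4-hydroxy-5,5-dimethyl-4-[(1Z,3S)-3-(tert-butyldimethylsilyloxy)hexa-1,5-dien-1-yl]cyclopent-2-en-1-one
Product: 11 (3aR,4R,6S,8aR)-6-(tert-butyldimethylsilyloxy)-8a-hydroxy-1,1,4-trimethyl-3,3a,4,5,6,8a-hexahydroazulen-2(1H)-one
Conditions: Fe(acac)3 (30 mol%), PhSiH3 (2.5 equiv, slow addition), EtOH/(CH2OH)2 5:1, 0.01 M, 60 °C
Reagents that add atoms: none
Why: Fe(acac)3 and PhSiH3 in ethanol form an iron hydride that transfers a hydrogen atom to the terminal CH2 of the monosubstituted alkene, creating the C6 methyl group and a nucleophilic secondary radical at C6. This radical adds 7-exo-trig to C5, the β-carbon of the 4-hydroxycyclopentenone, closing ring C; the C8 α-keto radical is then reduced and protonated by the solvent. The closest known reaction type is the iron-hydride hydrogen-atom-transfer reductive coupling of unactivated alkenes with enones in its intramolecular form, where seven-membered closures are rarer than five- and six-membered ones. C5 is set by the tether: C3 sits on one face of ring D, so C6 can reach C5 only on that face and the fusion is cis (C5–H β). C6 is set in a chair-like cycloheptene transition state with the quaternary C10 pseudo-equatorial, the small free C4 hydroxyl pseudo-axial, the C1 silyloxy group pseudo-equatorial (the reason for S at C1 and for leaving the tertiary alcohol unprotected) and the new methyl pseudo-equatorial, which places it α and anti to the C4 hydroxyl as in 25. The step needs hydrogen-atom transfer to the vinyl group only, which the catalyst provides because 1,2-disubstituted and electron-poor alkenes are poor acceptors; it also needs cyclisation to outrun reduction of the radical, which the cis C2=C3 bond and the quaternary carbinol promote by holding C6 near C5, supported by high dilution and slow silane addition.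

Step 7
Reactants: 11 (3aR,4R,6S,8aR)-6-(tert-butyldimethylsilyloxy)-8a-hydroxy-1,1,4-trimethyl-3,3a,4,5,6,8a-hexahydroazulen-2(1H)-one
Product: 13 (4R,6S,8aR)-6-(tert-butyldimethylsilyloxy)-1,1,4-trimethyl-8a-(trimethylsilyloxy)-4,5,6,8a-tetrahydroazulen-2(1H)-one, via ring D silyl enol ether 12 (not isolated)
Conditions: TMSOTf, Et3N, CH2Cl2, 0 °C; then Pd(OAc)2 (1.1 equiv), MeCN, rt
Reagents that add atoms: trimethylsilyl trifluoromethanesulfonate, C[Si](C)(C)OS(=O)(=O)C(F)(F)F
Why: Saegusa–Ito oxidation: soft enolisation can occur only toward C8 (C10 is quaternary, C1 is still masked) and also silylates the tertiary hydroxyl. Palladation on the convex face of ring D places palladium syn to the β C5–H, and β-hydride elimination gives the C5=C8 enone; the C5 centre is removed as planned and C4 and C6 are untouched.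

Step 8
Reactants: 13 (4R,6S,8aR)-6-(tert-butyldimethylsilyloxy)-1,1,4-trimethyl-8a-(trimethylsilyloxy)-4,5,6,8a-tetrahydroazulen-2(1H)-one
Product: 14 (4R,6S,8aR)-6,8a-dihydroxy-1,1,4-trimethyl-4,5,6,8a-tetrahydroazulen-2(1H)-one
Conditions: Bu4NF, AcOH, THF, 0 °C → rt
Reagents that add atoms: none
Why: Fluoride cleaves both silyl ethers; acetic acid buffers the alkoxides so that retro-aldol opening of the C4–C10 bond is avoided.

Step 9
Reactants: 14 (4R,6S,8aR)-6,8a-dihydroxy-1,1,4-trimethyl-4,5,6,8a-tetrahydroazulen-2(1H)-one
Product: 15 (4R,8aR)-8a-hydroxy-1,1,4-trimethyl-4,5-dihydroazulene-2,6(1H,8aH)-dione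
Conditions: DMP, NaHCO3, CH2Cl2, 0 °C → rt
Reagents that add atoms: none
Why: Dess–Martin oxidation of the secondary allylic alcohol at C1; the tertiary alcohol cannot be oxidised, and the buffer protects the doubly allylic carbinol from ionisation.

Step 10
Reactants: 15 (4R,8aR)-8a-hydroxy-1,1,4-trimethyl-4,5-dihydroazulene-2,6(1H,8aH)-dione
Product: 16 C2–C3 β-epoxide of 15 (cis oxirane syn to the C4 hydroxyl, C1 ketone)
Conditions: t-BuOOH, DBU (0.3 equiv), CH2Cl2, 0 °C
Reagents that add atoms: tert-butyl hydroperoxide, CC(C)(C)OO
Why: Weitz–Scheffer nucleophilic epoxidation: the peroxide anion adds to C3 of the cis-disubstituted enone and closes on C2, while the ring D enone is much slower because attack at C5 would create a quaternary centre. Hydrogen bonding to the C4 hydroxyl should deliver the peroxide to the β face, which also excludes Payne rearrangement; both epoxide centres are erased in step 13, so the facial outcome is not critical.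

Step 11
Reactants: 16 C2–C3 β-epoxide of 15
Product: 17 C7 (dimethylamino)methyl derivative of 16 (CH2NMe2 β, trans to the C6 methyl)
Conditions: LiN(SiMe3)2 (2.2 equiv), THF, −78 °C; then CH2=NMe2+ I−, −78 → 0 °C; H2O
Reagents that add atoms: N,N-dimethylmethyleneiminium iodide, C[N+](C)=C.[I-]
Why: After the hydroxyl, kinetic deprotonation occurs at C7, the only α-CH2 of the two ketones, and the lithium enolate is aminomethylated by the iminium salt (Mannich reaction); approach anti to the C6 methyl is expected, but this C7 centre is erased in step 12.

Step 12
Reactants: 17 C7 (dimethylamino)methyl derivative of 16; 18 4-hydroxy-5,6-dimethyl-2H-pyran-2-one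
Product: 21 epoxy ketone carrying at C7 (β) the (4-hydroxy-5,6-dimethyl-2-oxo-2H-pyran-3-yl)methyl group, via trimethylammonium iodide 19 (not isolated), via exo-methylene epoxy ketone 20 (not isolated)
Conditions: MeI, CH2Cl2, rt; then 18, DBU, MeCN, 0 °C → rt
Reagents that add atoms: none
Why: N-Methylation makes the amine a leaving group and DBU induces E1cB elimination to the α-methylene ketone, to which C3' of the deprotonated hydroxypyrone adds (Michael addition of a cyclic 1,3-dicarbonyl, as 4-hydroxycoumarins add to enones). C7 is protonated or equilibrated under the basic conditions to the isomer with C11 trans to the C6 methyl, both pseudo-equatorial.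

Step 13
Reactants: 21 epoxy ketone carrying the pyronylmethyl group at C7
Product: 23 ring B enol ether (C1=C2 conjugated with the C3 ketone; 1,2-anhydro-2-deoxy form of 25), via ring B hemiketal 22 (not isolated)
Conditions: Pd(PPh3)4 (10 mol%), dppe (10 mol%), toluene, 90 °C; then PPTS (20 mol%), 4 Å MS, 80 °C
Reagents that add atoms: none
Why: Zerovalent palladium with a chelating diphosphine isomerises α,β-epoxy ketones to 1,3-diketones (insertion into the C2–O bond, β-hydride elimination from the C3 alkoxide, reductive elimination); the acidic 1,3-diones this reaction normally delivers indicate that an acidic enol such as the hydroxypyrone is tolerated. The pyrone hydroxyl then traps the C1 ketone as a six-membered hemiketal, and mild acid dehydrates it toward C2, the only direction that gives a conjugated β-aryloxy enone, as 2-hydroxychromanones give chromones; C4 cannot dehydrate because it has no β-hydrogen.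

Step 14
Reactants: 23 ring B enol ether
Product: 25 target CNP0525404.1, via enol ether epoxide 24 (not isolated)
Conditions: DMDO, acetone, −20 → 0 °C; then H2O, pH 7 buffer, rt
Reagents that add atoms: dimethyldioxirane, CC1(C)OO1; water, O
Why: Dimethyldioxirane epoxidises the electron-rich C1=C2 bond of the β-aryloxy enone in preference to the electron-poor ring D enone and the pyrone (as in the epoxidation of chromone-type enol ethers), and water opens the alkoxy epoxide at the acetal carbon C1 (Rubottom-type oxidative hydration). Attack on the α face, anti to the pseudo-axial C4 hydroxyl, sets the C2 hydroxyl α; anti opening gives the C1 hydroxyl β directly, and C1 can in any case equilibrate by ring–chain tautomerism.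

Compound list

1 | 3-(trimethylsilyl)prop-2-ynal | C[Si](C)(C)C#CC=O | starting material
2 | allyltributylstannane | C=CC[Sn](CCCC)(CCCC)CCCC | starting material
3 | (S)-1-(trimethylsilyl)hex-5-en-1-yn-3-ol | C=CC[C@H](O)C#C[Si](C)(C)C | intermediate
4 | (S)-tert-butyldimethyl{[1-(trimethylsilyl)hex-5-en-1-yn-3-yl]oxy}silane (formed in the flask) | C=CC[C@H](O[Si](C)(C)C(C)(C)C)C#C[Si](C)(C)C | intermediate
5 | (S)-tert-butyl(hex-5-en-1-yn-3-yloxy)dimethylsilane | C=CC[C@H](O[Si](C)(C)C(C)(C)C)C#C | intermediate
6 | 2,2-dimethylcyclopentane-1,3-dione | CC1(C)C(=O)CCC1=O | starting material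
7 | 4-bromo-2,2-dimethylcyclopentane-1,3-dione (racemic, formed in the flask) | CC1(C)C(=O)CC(Br)C1=O | intermediate
8 | 2,2-dimethylcyclopent-4-ene-1,3-dione | CC1(C)C(=O)C=CC1=O | intermediate
9 | (S)-4-hydroxy-5,5-dimethyl-4-[(S)-3-(tert-butyldimethylsilyloxy)hex-5-en-1-yn-1-yl]cyclopent-2-en-1-one | C=CC[C@H](O[Si](C)(C)C(C)(C)C)C#C[C@@]1(O)C=CC(=O)C1(C)C | intermediate
10 | (R)-4-hydroxy-5,5-dimethyl-4-[(1Z,3S)-3-(tert-butyldimethylsilyloxy)hexa-1,5-dien-1-yl]cyclopent-2-en-1-one | C=CC[C@H](O[Si](C)(C)C(C)(C)C)/C=C\[C@@]1(O)C=CC(=O)C1(C)C | intermediate
11 | (3aR,4R,6S,8aR)-6-(tert-butyldimethylsilyloxy)-8a-hydroxy-1,1,4-trimethyl-3,3a,4,5,6,8a-hexahydroazulen-2(1H)-one (cis-fused; C1 α-OTBS, C4 β-OH, C5 β-H, C6 α-CH3) | C[C@@H]1C[C@H](O[Si](C)(C)C(C)(C)C)C=C[C@@]2(O)[C@@H]1CC(=O)C2(C)C | intermediate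
12 | ring D trimethylsilyl enol ether of 11 with the C4 hydroxyl silylated (formed in the flask) | C[C@@H]1C[C@H](O[Si](C)(C)C(C)(C)C)C=C[C@@]2(O[Si](C)(C)C)[C@@H]1C=C(O[Si](C)(C)C)C2(C)C | intermediate
13 | (4R,6S,8aR)-6-(tert-butyldimethylsilyloxy)-1,1,4-trimethyl-8a-(trimethylsilyloxy)-4,5,6,8a-tetrahydroazulen-2(1H)-one | C[C@@H]1C[C@H](O[Si](C)(C)C(C)(C)C)C=C[C@@]2(O[Si](C)(C)C)C1=CC(=O)C2(C)C | intermediate
14 | (4R,6S,8aR)-6,8a-dihydroxy-1,1,4-trimethyl-4,5,6,8a-tetrahydroazulen-2(1H)-one | C[C@@H]1C[C@H](O)C=C[C@@]2(O)C1=CC(=O)C2(C)C | intermediate
15 | (4R,8aR)-8a-hydroxy-1,1,4-trimethyl-4,5-dihydroazulene-2,6(1H,8aH)-dione | C[C@@H]1CC(=O)C=C[C@@]2(O)C1=CC(=O)C2(C)C | intermediate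
16 | C2–C3 β-epoxide of 15 (oxirane syn to the C4 hydroxyl) | C[C@@H]1CC(=O)[C@H]3O[C@H]3[C@@]2(O)C1=CC(=O)C2(C)C | intermediate
17 | C7 β-(dimethylamino)methyl derivative of 16 | C[C@@H]1[C@@H](CN(C)C)C(=O)[C@H]3O[C@H]3[C@@]2(O)C1=CC(=O)C2(C)C | intermediate
18 | 4-hydroxy-5,6-dimethyl-2H-pyran-2-one | Cc1oc(=O)cc(O)c1C | starting material
19 | trimethylammonium iodide of 17 (formed in the flask) | C[C@@H]1[C@@H](C[N+](C)(C)C)C(=O)[C@H]3O[C@H]3[C@@]2(O)C1=CC(=O)C2(C)C.[I-] | intermediate
20 | 7-methylene derivative of 16 (formed in the flask) | C[C@@H]1C(=C)C(=O)[C@H]3O[C@H]3[C@@]2(O)C1=CC(=O)C2(C)C | intermediate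
21 | 16 carrying at C7 (β) the (4-hydroxy-5,6-dimethyl-2-oxo-2H-pyran-3-yl)methyl group | C[C@@H]1[C@@H](Cc4c(O)c(C)c(C)oc4=O)C(=O)[C@H]3O[C@H]3[C@@]2(O)C1=CC(=O)C2(C)C | intermediate
22 | 2-deoxy-25: ring B hemiketal of the C1/C3 diketone (C1–OH β, formed in the flask) | Cc1oc(=O)c2c(c1C)O[C@]1(O)CC(=O)[C@@]3(O)C(=CC(=O)C3(C)C)[C@H](C)[C@H]1C2 | intermediate
23 | ring B enol ether: C1=C2 conjugated with the C3 ketone (C4 β-OH, C6 α-CH3, C7 α-H) | Cc1oc(=O)c2c(c1C)OC1=CC(=O)[C@@]3(O)C(=CC(=O)C3(C)C)[C@H](C)[C@H]1C2 | intermediate
24 | C1–C2 α-epoxide of 23 (formed in the flask) | Cc1oc(=O)c2c(c1C)O[C@]14O[C@@H]4C(=O)[C@@]3(O)C(=CC(=O)C3(C)C)[C@H](C)[C@H]1C2 | intermediate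
25 | CNP0525404.1 (C1 S, C2 R, C4 R, C6 R, C7 R; C1–OH β, C2–OH α, C4–OH β, C6–CH3 α, C11 β) | Cc1oc(=O)c2c(c1C)O[C@]1(O)[C@H](O)C(=O)[C@@]3(O)C(=CC(=O)C3(C)C)[C@H](C)[C@H]1C2 | target

Total step count: 14. Longest linear sequence: 13 steps (steps 1, 2 and 4–14, from 1); the branch from 6 joins at step 4.

Least certain steps

Step 6 (key step). The most likely failure is that the 7-exo closure is too slow, so the C6 radical is reduced or the vinyl group migrates along the chain by reversible hydrogen-atom transfer; a less likely one is cyclisation through the other chair, which would invert C6. Fallback: from 10, Markovnikov hydration of the vinyl group (Co(acac)2, PhSiH3, O2, THF) would give the secondary alcohol F1 as a mixture at the new carbinol carbon. Iodination with I2, PPh3 and imidazole, which leaves the tertiary alcohol alone, would give the secondary iodide F2. Tributyltin hydride added by syringe pump with AIBN in dilute benzene at 80 °C would then generate the same C6 radical in a chain process in which the hydrogen donor is kept scarce, and the cyclisation rejoins the route at 11.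

Step 4. The catalyst class is established mainly for aryl and simple alkenyl ketones, so face discrimination at this enedione may be weak, and methyl transfer from zinc may compete. Fallback: from 8, Corey–Bakshi–Shibata mono-reduction (2-methyl-CBS-oxazaborolidine of the antipode that gives the S alcohol, BH3·SMe2) would give (S)-4-hydroxy-5,5-dimethylcyclopent-2-en-1-one F3. After deprotonation of the hydroxyl with LiN(SiMe3)2, the lithium acetylide of 5 should add anti to the alkoxide to give the cis-diol F4, which is freed from its trans diastereomer by chromatography. MnO2 oxidation of the secondary allylic alcohol rejoins the route at 9. If the addition turned out syn, the R alcohol would be used instead.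

Step 5. The alkyne is flanked by a quaternary carbinol and a silyloxy carbon, so hydrogenation may be slow enough for saturation of the unhindered vinyl group to compete. Fallback: from 9, hydrogen gas is replaced by electron-transfer reduction with zinc activated by Cu(OAc)2 and AgNO3 in aqueous methanol, which reduces alkynes carrying propargylic oxygen to cis-alkenes and does not touch isolated alkenes; it rejoins the route at 10 without any new compound.

Step 13. Acid-promoted opening of the epoxide by the pyrone or C4 hydroxyl may precede palladium insertion, and in the second stage transannular ketalisation by the C4 hydroxyl or an α-ketol shift may compete with dehydration. Fallback: from 21, SmI2 in THF/MeOH at −78 °C would cleave the C2–O bond of the epoxy ketone to the β-hydroxy ketone F5, and DMP would oxidise the C3 carbinol to the diketone, which closes to 22; the route is rejoined there and PPTS gives 23 as in step 13.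

Step 14. Hydrogen-bond delivery by the C4 hydroxyl could send the oxidant to the β face, and the alkoxy epoxide could lose a proton toward a C1=C2 enol instead of adding water. Fallback: from 23, osmylation (OsO4 cat., N-methylmorpholine N-oxide, acetone/H2O) adds both oxygens in one concerted syn step without a cationic intermediate. Attack on the α face would give the cis-diol hemiketal F6, the C1 epimer of the target, which should mutarotate at C1 to 25.

Further compounds

F1 | step 6 | (R)-4-hydroxy-4-[(1Z,3S)-3-(tert-butyldimethylsilyloxy)-5-hydroxyhex-1-en-1-yl]-5,5-dimethylcyclopent-2-en-1-one (both configurations at the new carbinol carbon) | CC(O)C[C@H](O[Si](C)(C)C(C)(C)C)/C=C\[C@@]1(O)C=CC(=O)C1(C)C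
F2 | step 6 | (R)-4-hydroxy-4-[(1Z,3S)-3-(tert-butyldimethylsilyloxy)-5-iodohex-1-en-1-yl]-5,5-dimethylcyclopent-2-en-1-one (both configurations at the iodide carbon) | CC(I)C[C@H](O[Si](C)(C)C(C)(C)C)/C=C\[C@@]1(O)C=CC(=O)C1(C)C
F3 | step 4 | (S)-4-hydroxy-5,5-dimethylcyclopent-2-en-1-one | O=C1C=C[C@H](O)C1(C)C
F4 | step 4 | cis-1-[(S)-3-(tert-butyldimethylsilyloxy)hex-5-en-1-yn-1-yl]-5,5-dimethylcyclopent-2-ene-1,4-diol (alkynyl trans to the secondary hydroxyl) | C=CC[C@H](O[Si](C)(C)C(C)(C)C)C#C[C@@]1(O)C=C[C@H](O)C1(C)C
F0 | step 5 | none | none
F5 | step 13 | β-hydroxy ketone from 21: C1 ketone, C2 methylene, C3 β-hydroxyl | C[C@@H]1[C@@H](Cc4c(O)c(C)c(C)oc4=O)C(=O)C[C@@H](O)[C@@]2(O)C1=CC(=O)C2(C)C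
F6 | step 14 | C1 epimer of 25 (C1–OH α, ring B cis-fused) | Cc1oc(=O)c2c(c1C)O[C@@]1(O)[C@H](O)C(=O)[C@@]3(O)C(=CC(=O)C3(C)C)[C@H](C)[C@H]1C2
A1 | alternative 1 | methyl ketal bis(triethylsilyl) ether of 25 | Cc1oc(=O)c2c(c1C)O[C@]1(OC)[C@H](O[Si](CC)(CC)CC)C(=O)[C@@]3(O[Si](CC)(CC)CC)C(=CC(=O)C3(C)C)[C@H](C)[C@H]1C2
A2 | alternative 1 | ring B dihydropyran carboxylic acid (methyl ketal, bis(triethylsilyl) ether) | OC(=O)C2=CO[C@]1(OC)[C@H](O[Si](CC)(CC)CC)C(=O)[C@@]3(O[Si](CC)(CC)CC)C(=CC(=O)C3(C)C)[C@H](C)[C@H]1C2
A3 | alternative 1 | but-2-yne | CC#CC
A4 | alternative 2 | hydroazulene 4-hydroxycyclopentenone (C3 dioxolane, C1 silyl ether) | CC1(C)C(=O)C=C2[C@]1(O)C3(OCCO3)C[C@H](O[Si](C)(C)C(C)(C)C)C[C@H]2C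
A5 | alternative 2 | 2-isopropylfuran fused to the ring C cycloheptane (C3 dioxolane, C1 silyl ether) | CC(C)c1cc2c(o1)C3(OCCO3)C[C@H](O[Si](C)(C)C(C)(C)C)C[C@H]2C
A6 | alternative 2 | ring-opened (Z)-enedione | CC(C)C(=O)/C=C1\C(=O)C3(OCCO3)C[C@H](O[Si](C)(C)C(C)(C)C)C[C@H]1C
A7 | alternative 3 | hydroazulene keto ester with ring D alkene | COC(=O)[C@@H]1[C@@H](C)C2=CC3(OCCO3)C(C)(C)[C@@]2(O[Si](CC)(CC)CC)C(OC)=CC1=O
A8 | alternative 3 | β-keto ester tethered to the (E)-ethylidenecyclopentane | COC(=O)CC(=O)/C=C(/OC)[C@@]1(O[Si](CC)(CC)CC)/C(=C/C)CC2(OCCO2)C1(C)C
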